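**Strategy**

Ring B is not joined to ring C by an ether coupling; it is grown on the phenolic oxygen of ring C. The disconnection is the C4–C5 bond of ring B: a 4-hydroxy-3-isopropoxy-4-(1-aryloxyvinyl)cyclobutenone, built from isopropyl semisquarate and an α-lithiated vinyl ether of the ring C terphenyl phenol, is heated and rearranges (Moore) to a hydroquinone. This one operation closes ring B and sets its whole oxygen pattern, exploiting that ring B carries oxygens at C1, C2, C4 and C6 (C1/C4 para, hydrogens at C3/C5) with the C6 oxygen being the ether oxygen to ring C. Methylation, arylation with ring A and global dealkylation finish the synthesis.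

Key step: step 10

Remark on the chemistry: the target has no stereocentre, and because the outer trihydroxyphenyl rings are symmetric about their biaryl axes no atropisomers exist. The carbinol carbon of 20 is the only stereocentre in the route; it is made racemic and becomes sp2 in step 10.

Labels: ring A is the 3,5-dioxygenated phenoxy ring. Ring B carries O–ring A at C1, OH at C2, OH at C4 and O–ring C at C6. ArC stands for 2,4,6-trimethoxy-3,5-bis(2,4,6-trimethoxyphenyl)phenyl, the protected ring C with its two outer rings.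

**Route**

Step 1
Reactants: 1 2,4,6-trimethoxyphenol; 2 benzyl bromide
Product: 3 2-(benzyloxy)-1,3,5-trimethoxybenzene
Conditions: BnBr (1.1 equiv), K2CO3 (2 equiv), DMF, rt, Ar
Reagents that add atoms: benzyl bromide (2), BrCc1ccccc1
Why: Williamson etherification of the phenoxide; capping the oxidation-prone 4-methoxyphenol as a benzyl ether keeps the following bromination from diverting to a quinone.

Step 2
Reactants: 3 2-(benzyloxy)-1,3,5-trimethoxybenzene; 4 N-bromosuccinimide
Product: 5 2-(benzyloxy)-4,6-dibromo-1,3,5-trimethoxybenzene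
Conditions: NBS (2.1 equiv), MeCN, 0 °C to rt, dark
Reagents that add atoms: N-bromosuccinimide (4), O=C1CCC(=O)N1Br
Why: Electrophilic aromatic bromination; the two remaining ring positions are each activated by two ortho and one para alkoxy group, so both should brominate under mild polar conditions that leave the benzyl group untouched.

Step 3
Reactants: 5 2-(benzyloxy)-4,6-dibromo-1,3,5-trimethoxybenzene; 6 2,4,6-trimethoxyphenylboronic acid
Product: 7 2-(benzyloxy)-1,3,5-trimethoxy-4,6-bis(2,4,6-trimethoxyphenyl)benzene (ArC–OBn)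
Conditions: 6 (4 equiv), Pd(OAc)2 (10 mol%), SPhos (20 mol%), K3PO4 (6 equiv), toluene/H2O 10:1, 100 °C, Ar
Reagents that add atoms: 2,4,6-trimethoxyphenylboronic acid (6), COc1cc(OC)c(B(O)O)c(OC)c1
Why: Double Suzuki–Miyaura coupling; palladium with the bulky electron-rich biarylphosphine SPhos is an established system for tetra-ortho-substituted biaryls, and the large excess of the protodeboronation-prone boronic acid is meant to carry both bromides through.

Step 4
Reactants: 7 ArC–OBn
Product: 8 2,4,6-trimethoxy-3,5-bis(2,4,6-trimethoxyphenyl)phenol (ArC–OH, the ring C phenol)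
Conditions: H2 (1 atm), 10% Pd/C, EtOAc/MeOH, rt
Reagents that add atoms: none
Why: Catalytic hydrogenolysis of a benzyl aryl ether; aryl methyl ethers and the biaryl bonds are inert under these conditions.

Step 5
Reactants: 8 ArC–OH; 9 trichloroethylene
Product: 10 2-[(E)-1,2-dichloroethenyloxy]-1,3,5-trimethoxy-4,6-bis(2,4,6-trimethoxyphenyl)benzene (the (E)-1,2-dichlorovinyl ether of 8)
Conditions: Cl2C=CHCl (2 equiv), K2CO3 (2 equiv), DMF, 70 °C, Ar
Reagents that add atoms: trichloroethylene (9), ClC=C(Cl)Cl
Why: Base-mediated vinylation of a phenol with trichloroethylene, which runs through elimination to dichloroacetylene and anti addition of the phenoxide and so gives the E-configured dichlorovinyl ether (the alkene geometry is erased in step 6).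

Step 6
Reactants: 10 the (E)-1,2-dichlorovinyl ether of 8
Product: 13 2-(ethynyloxy)-1,3,5-trimethoxy-4,6-bis(2,4,6-trimethoxyphenyl)benzene (ArC–O–C≡CH), via chloroethynyl ether 11 (not isolated), via lithium aryloxyacetylide 12 (not isolated)
Conditions: n-BuLi (2.2 equiv), THF, −78 to −40 °C; then sat. aq NH4Cl, −78 °C; product kept cold and used at once
Reagents that add atoms: none
Why: Dehydrochlorination to the chloroalkyne followed by chlorine–lithium exchange is the standard conversion of 1,2-dichlorovinyl ethers into lithium alkynyl ether acetylides, and cold protonation gives the terminal ynol ether; at −78 °C without a diamine additive the aryl C–H bonds between methoxy groups should not be lithiated.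

Step 7
Reactants: 13 ArC–O–C≡CH; 14 tributyltin hydride
Product: 15 tributyl[1-(ArC-oxy)ethenyl]stannane
Conditions: Bu3SnH (1.1 equiv, slow addition), Pd(PPh3)4 (3 mol%), THF, 0 °C to rt; chromatography on Et3N-deactivated silica
Reagents that add atoms: tributyltin hydride (14), CCCC[SnH](CCCC)CCCC
Why: Palladium-catalysed syn hydrostannation of an alkynyl ether, a reaction type that delivers tin to the oxygen-bearing carbon; with a terminal alkyne this gives the 1,1-disubstituted α-stannyl vinyl ether, so no alkene geometry has to be controlled.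

Step 8
Reactants: 16 diisopropyl squarate
Product: 18 3-isopropoxycyclobut-3-ene-1,2-dione (isopropyl semisquarate), via hydroxycyclobutenone 17 (not isolated)
Conditions: LiAlH(OtBu)3 (1.05 equiv), THF, −78 to 0 °C, dilute HCl work-up; crude 17, conc. HCl (cat.), CH2Cl2, rt
Reagents that add atoms: water, O
Why: Known two-stage semisquarate preparation: the hindered hydride reduces one carbonyl only, and acid then ionises the allylic hydroxyl, water adds to the alkoxy-stabilised cation and isopropanol is expelled to leave the dione.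

Step 9
Reactants: 15 tributyl[1-(ArC-oxy)ethenyl]stannane; 18 3-isopropoxycyclobut-3-ene-1,2-dione
Product: 20 racemic 4-hydroxy-3-isopropoxy-4-[1-(ArC-oxy)ethenyl]cyclobut-2-en-1-one, via aryloxyvinyllithium 19 (not isolated)
Conditions: n-BuLi (1.05 equiv), THF, −78 °C, 20 min; cannulated into 18 (1.3 equiv), THF, −78 °C; sat. aq NH4Cl, −78 °C; NaHCO3 wash, Et3N-deactivated silica
Reagents that add atoms: 3-isopropoxycyclobut-3-ene-1,2-dione (18), CC(C)OC1=CC(=O)C1=O
Why: Tin–lithium exchange gives the α-aryloxyvinyllithium (an open-chain relative of the routinely used 2-lithiobenzofuran), which adds 1,2 to the ketone carbonyl next to the isopropoxy-bearing carbon because the other carbonyl is deactivated as part of a vinylogous ester; the carbinol stereocentre forms as a racemate and is destroyed in step 10.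

Step 10
Reactants: 20 racemic 4-hydroxy-3-isopropoxy-4-[1-(ArC-oxy)ethenyl]cyclobut-2-en-1-one
Product: 23 2-isopropoxy-6-(ArC-oxy)benzene-1,4-diol, via dienylketene 21 (not isolated), via cyclohexadienone 22 (not isolated)
Conditions: toluene (degassed, 0.01 M), 110 °C, Ar; aq Na2S2O4 wash; crude product taken on without exposure to air
Reagents that add atoms: none
Why: Moore rearrangement: heating opens the cyclobutenone by 4π conrotatory electrocyclic ring opening to the (Z)-dienylketene 21, whose ketene carbon and terminal vinyl CH2 then bond in a thermal 6π disrotatory electrocyclisation (the new C4–C5 bond of ring B), and the cyclohexadienone 22 enolises to the aromatic hydroquinone. The closest known reaction type is the thermal ring expansion of squarate-derived 4-alkenyl-4-hydroxycyclobutenones, including cases with an α-alkoxyalkenyl group such as 2-dihydropyranyl. Ring B is therefore closed by a six-electron electrocyclic ring closure and not by an ionic cyclisation, so no external reagent is involved. No stereocentre is created, and the racemic carbinol centre of 20 becomes an sp2 carbon. The selectivity needed is torquoselectivity in the ring opening: the electron-donating hydroxyl on C4 of the cyclobutenone rotates outward, which turns the vinyl group inward next to the ketene and allows closure, whereas the opposite rotation would lead to a butenolide. The oxygen pattern (C1 OH, C2 O-isopropyl, C4 OH, C6 O–ring C, hydrogens at C3 and C5) follows from the constitution of 20 and cannot scramble.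

Step 11
Reactants: 23 2-isopropoxy-6-(ArC-oxy)benzene-1,4-diol; 24 iodomethane
Product: 25 2-isopropoxy-4-methoxy-6-(ArC-oxy)phenol
Conditions: MeI (1.05 equiv), K2CO3 (1.1 equiv), acetone (degassed), rt, Ar
Reagents that add atoms: iodomethane (24), CI
Why: Williamson methylation with limiting weak base should alkylate only the C4 hydroxyl, which is unhindered and the more acidic one (two meta oxygens), whereas the C1 hydroxyl is flanked by the isopropoxy and the bulky ArC-oxy groups; methyl is chosen because it is removed with the other methyl ethers in step 13, so no separate deprotection is needed.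

Step 12
Reactants: 25 2-isopropoxy-4-methoxy-6-(ArC-oxy)phenol; 26 1-iodo-3,5-dimethoxybenzene
Product: 27 1-(3,5-dimethoxyphenoxy)-2-isopropoxy-4-methoxy-6-(ArC-oxy)benzene
Conditions: 26 (1.5 equiv), CuI (copper monoiodide, 10 mol%), picolinic acid (20 mol%), K3PO4 (2 equiv), DMSO, 90 °C, Ar
Reagents that add atoms: 1-iodo-3,5-dimethoxybenzene (26), COc1cc(I)cc(OC)c1
Why: Ullmann-type copper-catalysed diaryl ether synthesis; the copper–picolinic acid system is established for phenols with two ortho substituents, and the iodoarene partner is unhindered.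

Step 13
Reactants: 27 1-(3,5-dimethoxyphenoxy)-2-isopropoxy-4-methoxy-6-(ArC-oxy)benzene
Product: 28 CNP0228669.0, 5-[2,4-dihydroxy-6-(ring C aryloxy)phenoxy]benzene-1,3-diol in which the ring C aryl is 2,4,6-trihydroxy-3,5-bis(2,4,6-trihydroxyphenyl)phenyl
Conditions: BBr3 (30 equiv), CH2Cl2, −78 °C to rt; ice/H2O; reversed-phase chromatography
Reagents that add atoms: none
Why: Lewis-acid ether cleavage with BBr3 should remove all twelve methyl ethers and the isopropyl ether by bromide attack on the O-alkyl carbon of the borane adducts (the aryl borates hydrolyse on work-up), whereas the two diaryl ether bonds and the biaryl bonds offer no alkyl carbon and should survive.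

**Compound list**

1 | 2,4,6-trimethoxyphenol | COc1cc(OC)c(O)c(OC)c1 | starting material
2 | benzyl bromide | BrCc1ccccc1 | starting material
3 | 2-(benzyloxy)-1,3,5-trimethoxybenzene | c1ccccc1COc1c(OC)cc(OC)cc1OC | intermediate
4 | N-bromosuccinimide | O=C1CCC(=O)N1Br | starting material
5 | 2-(benzyloxy)-4,6-dibromo-1,3,5-trimethoxybenzene | c1ccccc1COc1c(OC)c(Br)c(OC)c(Br)c1OC | intermediate
6 | 2,4,6-trimethoxyphenylboronic acid | COc1cc(OC)c(B(O)O)c(OC)c1 | starting material
7 | 2-(benzyloxy)-1,3,5-trimethoxy-4,6-bis(2,4,6-trimethoxyphenyl)benzene | c1ccccc1COc1c(OC)c(-c2c(OC)cc(OC)cc2OC)c(OC)c(-c2c(OC)cc(OC)cc2OC)c1OC | intermediate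
8 | 2,4,6-trimethoxy-3,5-bis(2,4,6-trimethoxyphenyl)phenol | Oc1c(OC)c(-c2c(OC)cc(OC)cc2OC)c(OC)c(-c2c(OC)cc(OC)cc2OC)c1OC | intermediate
9 | trichloroethylene | ClC=C(Cl)Cl | starting material
10 | 2-[(E)-1,2-dichloroethenyloxy]-1,3,5-trimethoxy-4,6-bis(2,4,6-trimethoxyphenyl)benzene | Cl/C=C(/Cl)Oc1c(OC)c(-c2c(OC)cc(OC)cc2OC)c(OC)c(-c2c(OC)cc(OC)cc2OC)c1OC | intermediate
11 | 2-(chloroethynyloxy)-1,3,5-trimethoxy-4,6-bis(2,4,6-trimethoxyphenyl)benzene | ClC#COc1c(OC)c(-c2c(OC)cc(OC)cc2OC)c(OC)c(-c2c(OC)cc(OC)cc2OC)c1OC | intermediate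
12 | lithium 2-(ArC-oxy)acetylide | [Li]C#COc1c(OC)c(-c2c(OC)cc(OC)cc2OC)c(OC)c(-c2c(OC)cc(OC)cc2OC)c1OC | intermediate
13 | 2-(ethynyloxy)-1,3,5-trimethoxy-4,6-bis(2,4,6-trimethoxyphenyl)benzene | C#COc1c(OC)c(-c2c(OC)cc(OC)cc2OC)c(OC)c(-c2c(OC)cc(OC)cc2OC)c1OC | intermediate
14 | tributyltin hydride | CCCC[SnH](CCCC)CCCC | starting material
15 | tributyl[1-(ArC-oxy)ethenyl]stannane | C=C(Oc1c(OC)c(-c2c(OC)cc(OC)cc2OC)c(OC)c(-c2c(OC)cc(OC)cc2OC)c1OC)[Sn](CCCC)(CCCC)CCCC | intermediate
16 | diisopropyl squarate (3,4-diisopropoxycyclobut-3-ene-1,2-dione) | CC(C)OC1=C(OC(C)C)C(=O)C1=O | starting material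
17 | racemic 4-hydroxy-2,3-diisopropoxycyclobut-2-en-1-one | CC(C)OC1=C(OC(C)C)C(O)C1=O | intermediate
18 | 3-isopropoxycyclobut-3-ene-1,2-dione | CC(C)OC1=CC(=O)C1=O | intermediate
19 | [1-(ArC-oxy)ethenyl]lithium | [Li]C(=C)Oc1c(OC)c(-c2c(OC)cc(OC)cc2OC)c(OC)c(-c2c(OC)cc(OC)cc2OC)c1OC | intermediate
20 | racemic 4-hydroxy-3-isopropoxy-4-[1-(ArC-oxy)ethenyl]cyclobut-2-en-1-one | CC(C)OC1=CC(=O)C1(O)C(=C)Oc1c(OC)c(-c2c(OC)cc(OC)cc2OC)c(OC)c(-c2c(OC)cc(OC)cc2OC)c1OC | intermediate
21 | (Z)-4-hydroxy-3-isopropoxy-5-(ArC-oxy)hexa-1,3,5-trien-1-one (dienylketene, ketene and vinyl groups cis) | O=C=C/C(OC(C)C)=C(/O)C(=C)Oc1c(OC)c(-c2c(OC)cc(OC)cc2OC)c(OC)c(-c2c(OC)cc(OC)cc2OC)c1OC | intermediate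
22 | 4-hydroxy-3-isopropoxy-5-(ArC-oxy)cyclohexa-2,4-dien-1-one | O=C1C=C(OC(C)C)C(O)=C(Oc2c(OC)c(-c3c(OC)cc(OC)cc3OC)c(OC)c(-c3c(OC)cc(OC)cc3OC)c2OC)C1 | intermediate
23 | 2-isopropoxy-6-(ArC-oxy)benzene-1,4-diol | CC(C)Oc1cc(O)cc(Oc2c(OC)c(-c3c(OC)cc(OC)cc3OC)c(OC)c(-c3c(OC)cc(OC)cc3OC)c2OC)c1O | intermediate
24 | iodomethane | CI | starting material
25 | 2-isopropoxy-4-methoxy-6-(ArC-oxy)phenol | CC(C)Oc1cc(OC)cc(Oc2c(OC)c(-c3c(OC)cc(OC)cc3OC)c(OC)c(-c3c(OC)cc(OC)cc3OC)c2OC)c1O | intermediate
26 | 1-iodo-3,5-dimethoxybenzene | COc1cc(I)cc(OC)c1 | starting material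
27 | 1-(3,5-dimethoxyphenoxy)-2-isopropoxy-4-methoxy-6-(ArC-oxy)benzene | CC(C)Oc1cc(OC)cc(Oc2c(OC)c(-c3c(OC)cc(OC)cc3OC)c(OC)c(-c3c(OC)cc(OC)cc3OC)c2OC)c1Oc1cc(OC)cc(OC)c1 | intermediate
28 | CNP0228669.0 | Oc1cc(O)cc(Oc2c(O)cc(O)cc2Oc2c(O)c(-c3c(O)cc(O)cc3O)c(O)c(-c3c(O)cc(O)cc3O)c2O)c1 | target

**Step count and risks**

Total step count: 13. Longest linear sequence: 12 (steps 1–7 and 9–13; step 8 is a one-step side branch).

Steps most likely to fail:

Step 10 (key step). The ring opening may partly proceed with the hydroxyl turned inward, so that the ketene is captured as a lactone instead of closing ring B. Traces of acid may also strip the enol ether or the isopropoxy group before the ring opens, and the electron-rich hydroquinone may autoxidise during isolation. Fallback, setting out from phenol 8: ring B would be taken from a preformed arene and the C6 ether made by nucleophilic aromatic substitution. Phenol 8 with commercial 2,6-difluoro-4-methoxybenzaldehyde (COc1cc(F)c(C=O)c(F)c1, in excess; K2CO3, DMF, 90 °C) should give 2-fluoro-4-methoxy-6-(ArC-oxy)benzaldehyde F1. Displacement of the second activated fluoride with NaOCH(CH3)2 in THF/isopropanol at 0 °C to rt should give 2-isopropoxy-4-methoxy-6-(ArC-oxy)benzaldehyde F2. Baeyer–Villiger (Dakin-type) oxidation with mCPBA in CH2Cl2 at 0 °C should give 2-isopropoxy-4-methoxy-6-(ArC-oxy)phenyl formate F3, and methanolysis (cat. K2CO3, MeOH) comes back to the route at phenol 25.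

Step 3. Protodeboronation of the di-ortho-methoxy boronic acid may outpace the two hindered transmetalations, so that the coupling stalls after one aryl group or ends in hydrodebromination. Fallback, setting out from dibromide 5: a Negishi coupling. 1,3,5-Trimethoxybenzene is lithiated (n-BuLi, THF, 0 °C to rt) to (2,4,6-trimethoxyphenyl)lithium F4 and transmetalated with ZnCl2 to (2,4,6-trimethoxyphenyl)zinc chloride F5. This is coupled twice with 5 using Pd2(dba)3 and RuPhos in THF/NMP at 70 °C, coming back to the route at 7.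

Step 12. Carbon–oxygen bond formation at the phenoxide, which is flanked on both sides, may be too slow at copper, leaving reduction of the iodoarene and incomplete conversion as the main outcomes. Fallback, setting out from phenol 25: metal-free arylation with a diaryliodonium salt. Iodoarene 26 is oxidised with mCPBA and TsOH·H2O in MeCN, and the trivalent iodine species is captured by 1,3,5-trimethoxybenzene to give (3,5-dimethoxyphenyl)(2,4,6-trimethoxyphenyl)iodonium tosylate F6. The potassium phenoxide of 25 (KOtBu, THF, 0 °C to rt) should take the 3,5-dimethoxyphenyl group from F6, the trimethoxyphenyl group acting as the ligand that is not transferred, and the route is rejoined at 27.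

**Further compounds**

F1 | step 10 | 2-fluoro-4-methoxy-6-(ArC-oxy)benzaldehyde | COc1cc(F)c(C=O)c(Oc2c(OC)c(-c3c(OC)cc(OC)cc3OC)c(OC)c(-c3c(OC)cc(OC)cc3OC)c2OC)c1
F2 | step 10 | 2-isopropoxy-4-methoxy-6-(ArC-oxy)benzaldehyde | COc1cc(OC(C)C)c(C=O)c(Oc2c(OC)c(-c3c(OC)cc(OC)cc3OC)c(OC)c(-c3c(OC)cc(OC)cc3OC)c2OC)c1
F3 | step 10 | 2-isopropoxy-4-methoxy-6-(ArC-oxy)phenyl formate | COc1cc(OC(C)C)c(OC=O)c(Oc2c(OC)c(-c3c(OC)cc(OC)cc3OC)c(OC)c(-c3c(OC)cc(OC)cc3OC)c2OC)c1
F4 | step 3 | (2,4,6-trimethoxyphenyl)lithium | [Li]c1c(OC)cc(OC)cc1OC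
F5 | step 3 | (2,4,6-trimethoxyphenyl)zinc chloride | Cl[Zn]c1c(OC)cc(OC)cc1OC
F6 | step 12 | (3,5-dimethoxyphenyl)(2,4,6-trimethoxyphenyl)iodonium 4-methylbenzenesulfonate | COc1cc(OC)cc([I+]c2c(OC)cc(OC)cc2OC)c1.Cc1ccc(S(=O)(=O)[O-])cc1
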